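## The problem

Compound 15 is a 2,3-dihydrobenzofuran. Ring A is fused to the oxygen ring O1–C2–C3–C3a–C7a and carries a methoxy group at C7 and a 2-(methoxycarbonyl)ethyl chain at C5. C2 carries ring B (4-hydroxy-3,5-dimethoxyphenyl) and C3 carries the hydroxymethyl carbon, called C9 here. The two ring stereocentres are adjacent, (2S,3R), with aryl and hydroxymethyl trans. Trans is the more stable arrangement, and C3 is epimerisable whenever C9 stands at the carboxyl level, so a correctly set C2 can dictate C3 by equilibration; the reverse relay would need a stereocontrolled bond formation at the benzylic carbon. The C2–O1 bond is a benzylic ether of an electron-rich arene and also an aryl ether, so it is open to ionisation in acid and to hydrogenolysis. The free phenol of ring B is easily oxidised toward a quinone methide through C2 and is best kept masked to the end. Two ester-level carbons must finish in different oxidation states (C9 as alcohol, the chain terminus as methyl ester), which argues for building the chain after C9 is reduced. The enabling feature is that C3a and C7a are neighbours on ring A and bear C3 and O1, while C3–C2–O1 is the α-carbon, carbinol carbon and hydroxyl oxygen of a β-aryl-β-hydroxy ester whose carboxyl carbon is C9.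

## Retrosynthesis

**15 back to 14, then to 12 and 13.** The saturated chain and the free phenol of 15 both arise by addition of hydrogen, so 15 is traced to the benzyl-protected (E)-enoate 14. The C=C bond of 14 is cut by olefination to aldehyde 12 and phosphonate 13. A Heck coupling on a 5-halo compound would require a second halogen to survive the palladium chemistry of the key step, and a ready-made propanoate chain has α-protons that would not survive its strong base. The aldehyde handle is already present in the ring A starting material. The forward steps must spare the C2–O1 bond; alkene geometry does not matter.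

**12 back to 10.** C9 is raised to the methyl ester and the aldehyde is masked as its dimethyl acetal, giving 10 (the forward hydrolysis passes through acetal alcohol 11). At the ester level C3 can be set by equilibration toward trans instead of by a selective reaction. The acetal is the smallest mask that withstands amide bases and enolates. The forward direction needs one hydride reduction and one brief acid treatment that does not ionise C2–O1.

**10 back to 3 and 8 (through 9).** Both bonds from ring A to the heterocycle are cut, C3–C3a and O1–C7a. Cutting O1–C2 would need C3 preset and relayed to C2, and cutting C2–C3 would need a tethered benzyl ether and a diazo ester. The chosen cut instead splits 10 into two fragments of similar size and removes the ring and one stereocentre together. What remains is arene 3, with bromide on the future C3a and triflate on the future C7a, and β-hydroxy ester 8, whose single stereocentre is the future C2. The forward reaction must join the enolate carbon of the dianion of 8 to the bromide carbon first (open-chain 9), then the alkoxide oxygen to the triflate carbon, without breaking the carbinol C–O bond, and must deliver the trans ester. The regiochemistry of the annulation rests on bromide reacting before triflate.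

**8 back to 7, then to 5 and 6, then to 4.** The carbinol C–H bond of 8 is traced to β-keto ester 7, a substrate built for chelation-controlled asymmetric hydrogenation. This is preferred to an asymmetric acetate aldol because catalyst-controlled reduction of β-keto esters is among the most dependable routes to enantiopure secondary alcohols. Compound 7 is cut between α-carbon and carboxyl carbon (the future C3–C9 bond) to ketone 5 and carbonate 6, and 5 is the benzyl ether of commercial 4. The forward steps must give high enantiomeric purity at an electron-rich benzylic carbinol.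

**3 back to 2 and 1.** Removing the acetal and then the sulfonyl group leads to 1, which has all four ring A substituents in place: hydroxyl on the future C7a, bromine on the future C3a, methoxy on C7 and formyl on C5. Sulfonylation comes first, so the acetal is formed on an electron-poor aldehyde and never meets the sulfonylating agent.

## Roads not taken

**Alternative 1:** The cut runs through C3–C9 and the C2–ring B bond, across the C2=C3 bond of an aromatic benzofuran. Forward, benzofuranyl boronic ester A2 and aryllithium A3 would form an ate complex. A chiral π-allylpalladium electrophile would attack it at C3 while ring B migrates from boron to C2, giving the dearomatised tertiary boronic ester A1 with aryl and allyl trans.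
- Merits: three simple components are joined in one catalytic enantioselective event that makes both C–C bonds and both ring stereocentres, and the flat benzofuran is easy to prepare.
- Weak points: boron must be replaced by hydrogen at a tertiary, benzylic, oxygen-bearing carbon with full stereochemical fidelity. The allyl group has two carbons too many, so alkene migration, oxidative cleavage and reduction are needed to reach C9, through an epimerisable C3 aldehyde and with electron-rich arenes exposed to an oxidant. The metallate shift is established for indole boronates; a benzofuran is a weaker C3 nucleophile, and an unsubstituted allyl fragment gives the catalyst little to discriminate the heteroarene faces.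
- Comparison: this road sets both centres by catalyst control in one step, which the chosen plan does not (it needs a separate hydrogenation for C2 and thermodynamics for C3). The chosen plan sets against this a C2–H delivered directly, C9 one hydride reduction from the alcohol, and a shorter endgame.

**Alternative 2:** Only O1–C2 is cut. Precursor A5 is an open-chain 1,2-diarylpropane in which C3 already carries ring A (as a silyl-protected phenol), the silyloxymethyl group and the benzylic CH2 of ring B. Ag2O would oxidise the 4-alkyl-2,6-dimethoxyphenol of A5 to the para-quinone methide. KHF2 would then free the ring A phenoxide, which adds to C2 in a 5-exo-trig closure to give A4, one desilylation from 15.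
- Merits: the closure imitates the way this class of natural products forms, is mild, needs no transition metal, tolerates the finished side chain and ends almost at the target.
- Weak points: the stereochemical burden moves to A5, whose diaryl-substituted stereocentre needs its own auxiliary- or catalyst-based synthesis in a longer linear sequence. That centre is lost if the quinone methide tautomerises to the styrene. C2 is set only by 1,2-induction from C3, and the oxidant must act on one phenol while the other stays silylated.
- Comparison: for the ring-closing event this road is the safer one, since phenoxide addition to a quinone methide is a known reaction type, and it finishes closer to the target. The chosen plan sets against this its convergence (fragments of two and three steps), a C2 fixed by ketone hydrogenation instead of relay, and a configurationally robust stereocentre-bearing precursor (8).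

**Alternative 3:** The cut is C3–C3a, made by migration. In flavanone A7 ring A sits on the carbonyl carbon. PhI(OAc)2 and H2SO4 in trimethyl orthoformate would place trivalent iodine on C3 of the enol ether anti to the C2 aryl group. Ring A then shifts from the carbonyl carbon to C3 as iodobenzene leaves, and the former carbonyl carbon becomes the methyl ester of A6 (trans).
- Merits: oxidative ring contraction of flavanones to trans-2-aryl-2,3-dihydrobenzofuran-3-carboxylates is a known reaction type, it is metal-free, C2 relays cleanly to C3, and the ester of A6 is at the same oxidation level as in 10.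
- Weak points: an enantiopure flavanone with an electron-rich 2-aryl group is required, and such flavanones lose configuration by reversible retro-oxa-Michael ring opening, the more so in strong acid. The trivalent iodine reagent forces ring B to be deactivated as a pivalate, and the bromine needed for the later chain lowers the migratory aptitude of ring A. The chain then costs a separate Heck coupling, and the pivalate must be removed.
- Comparison: the key step of this road has direct precedent, which the chosen plan cannot claim, and the step count after ring formation is about the same. The chosen plan sets against this a stereogenic carbinol kept in an acyclic β-hydroxy ester that never meets strong acid or an oxidant, and a convergent formation of both ring bonds with no protecting-group change on ring B.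

Key step: step 6

## Remarks on the chemistry

- Assumption: RuCl2[(R)-BINAP] is taken to deliver hydrogen to aryl β-keto ester 7 from the same face as to alkyl β-keto esters; that face corresponds to the (S) descriptor in 8 because aryl outranks CH2CO2Me.
- The target is taken as the (2S,3R)-trans isomer encoded by its SMILES; ring numbering is O1, C2, C3, C3a, C4–C7, C7a, with C9 the hydroxymethyl carbon.

## Route

Step 1
Reactants: 1 5-bromovanillin (3-bromo-4-hydroxy-5-methoxybenzaldehyde)
Product: 2 2-bromo-4-formyl-6-methoxyphenyl trifluoromethanesulfonate
Conditions: Tf2O, pyridine, CH2Cl2, 0 °C → rt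
Reagents that add atoms: trifluoromethanesulfonic anhydride, O=S(=O)(OS(=O)(=O)C(F)(F)F)C(F)(F)F
Why: O-sulfonylation of a phenol; the acidic, doubly ortho-substituted phenol of 1 should be triflated cleanly and the aldehyde is inert to the reagent.

Step 2
Reactants: 2 2-bromo-4-formyl-6-methoxyphenyl trifluoromethanesulfonate
Product: 3 2-bromo-4-(dimethoxymethyl)-6-methoxyphenyl trifluoromethanesulfonate
Conditions: HC(OMe)3, MeOH, p-TsOH (cat.), rt; Et3N quench
Reagents that add atoms: trimethyl orthoformate, COC(OC)OC; methanol, CO
Why: Acid-catalysed acetalisation with the orthoformate as water scavenger; the electron-poor aldehyde is a good electrophile, triflate and bromide are inert to acid, and the acetal masks the aldehyde against the base and enolate of step 6.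

Step 3
Reactants: 4 acetosyringone (1-(4-hydroxy-3,5-dimethoxyphenyl)ethanone)
Product: 5 1-(4-benzyloxy-3,5-dimethoxyphenyl)ethanone
Conditions: BnBr, K2CO3, DMF, 60 °C
Reagents that add atoms: benzyl bromide, BrCc1ccccc1
Why: Williamson ether synthesis on the phenoxide; the benzyl ether protects the oxidation-prone phenol of ring B through base, hydride and acid and is removed in the final hydrogenation.

Step 4
Reactants: 5 1-(4-benzyloxy-3,5-dimethoxyphenyl)ethanone; 6 dimethyl carbonate
Product: 7 methyl 3-(4-benzyloxy-3,5-dimethoxyphenyl)-3-oxopropanoate
Conditions: NaH, THF, reflux (6 in excess); then aq. HCl, 0 °C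
Reagents that add atoms: none
Why: Crossed Claisen condensation of the ketone enolate with the carbonate, driven by deprotonation of the β-keto ester formed; it installs the carboxyl carbon that becomes C9.

Step 5
Reactants: 7 methyl 3-(4-benzyloxy-3,5-dimethoxyphenyl)-3-oxopropanoate
Product: 8 methyl (3S)-3-(4-benzyloxy-3,5-dimethoxyphenyl)-3-hydroxypropanoate
Conditions: RuCl2[(R)-BINAP](dmf)n (1 mol %), H2 (10 atm), MeOH, 50 °C
Reagents that add atoms: none
Why: Noyori asymmetric hydrogenation of a β-keto ester; ketone and ester oxygens chelate ruthenium and the (R)-BINAP ligand directs hydride to one ketone face, setting the future C2 as (S). Aryl benzyl ethers are not cleaved by this homogeneous catalyst.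

Step 6
Reactants: 8 methyl (3S)-3-(4-benzyloxy-3,5-dimethoxyphenyl)-3-hydroxypropanoate; 3 2-bromo-4-(dimethoxymethyl)-6-methoxyphenyl trifluoromethanesulfonate
Product: 10 methyl (2S,3S)-2-(4-benzyloxy-3,5-dimethoxyphenyl)-5-(dimethoxymethyl)-7-methoxy-2,3-dihydro-1-benzofuran-3-carboxylate (2,3-trans), via open-chain α-aryl β-hydroxy ester triflate 9 (not isolated)
Conditions: LiN(SiMe3)2 (3.3 equiv), toluene, −20 °C → rt; then 3, Pd(dba)2 (5 mol %), P(t-Bu)3 (6 mol %), rt → 80 °C; then MeOH, rt; aq. NaHCO3 work-up
Reagents that add atoms: none
Why: Proposed new method: LiN(SiMe3)2 converts 8 into its chelated dilithium alkoxide–enolate (the dianion of the Fráter–Seebach alkylation); zerovalent palladium bearing one P(t-Bu)3 inserts into the less hindered C–Br bond of 3 ahead of the doubly ortho-substituted C–OTf bond, and transmetalation with C–C reductive elimination joins the enolate carbon to the ring (C3–C3a) to give 9. The third equivalent of base turns 9 into its alkoxide–enolate, which blocks retro-aldol cleavage; a second oxidative addition at the neighbouring triflate gives an arylpalladium species that the adjacent lithium alkoxide captures, and C–O reductive elimination from the resulting six-membered aryl(alkoxo)palladium chelate closes the dihydrofuran (O1–C7a), the oxygen bonding to the ipso carbon in a closure that is 5-exo in ring-size terms. The closest known reaction types are the Pd-catalysed α-arylation of ester enolates with aryl bromides, the Pd-catalysed intramolecular etherification of secondary alcohols with ortho-haloarenes (which keeps carbinol configuration), and the domino C-arylation/O-arylation of ketone enolates with 1,2-dihaloarenes to benzofurans; new here are the ester dianion as C,O-dinucleophile and the saturated, stereodefined product. C2 is not made in this step: its C–O bond is never broken and the β-oxido group of a dianion is too poor a leaving group to eliminate, so the configuration from step 5 is carried through. C3 is the one new stereocentre and is set thermodynamically: the ring-closed ester stays as its lithium enolate until the methanol quench, and the lithium methoxide formed there equilibrates the α-proton to the trans isomer, in which ester and aryl group avoid each other. Ring opening of that enolate would be the reverse of a 5-endo-trig closure (the C2–O1 bond lies in the nodal plane of the enolate), so equilibration at C3 should not reach C2. The step needs bromide before triflate (secured by the bulky monophosphine and the steric difference between the two sites, which fixes which ring carbon receives carbon and which oxygen), C- before O-arylation of the dianion (secured by the faster transmetalation and reductive elimination of the enolate), and reductive elimination ahead of β-hydride loss from the palladium alkoxide (favoured by the bulky ligand and the five-membered ring being formed).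

Step 7
Reactants: 10 methyl (2S,3S)-2-(4-benzyloxy-3,5-dimethoxyphenyl)-5-(dimethoxymethyl)-7-methoxy-2,3-dihydro-1-benzofuran-3-carboxylate
Product: 12 (2S,3R)-2-(4-benzyloxy-3,5-dimethoxyphenyl)-3-(hydroxymethyl)-7-methoxy-2,3-dihydro-1-benzofuran-5-carbaldehyde, via acetal alcohol 11 (not isolated)
Conditions: LiAlH4, THF, 0 °C; EtOAc quench; then 1 M HCl, THF–H2O, rt (brief)
Reagents that add atoms: water, O
Why: Ester reduction by LiAlH4, then acid-catalysed acetal hydrolysis in the acidic work-up; neither operation breaks a bond at C2 or C3 (the descriptor at C3 changes from S to R only through priorities), and the benzyl and methyl ethers are stable to both.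

Step 8
Reactants: 12 (2S,3R)-2-(4-benzyloxy-3,5-dimethoxyphenyl)-3-(hydroxymethyl)-7-methoxy-2,3-dihydro-1-benzofuran-5-carbaldehyde; 13 trimethyl phosphonoacetate
Product: 14 methyl (2E)-3-[(2S,3R)-2-(4-benzyloxy-3,5-dimethoxyphenyl)-3-(hydroxymethyl)-7-methoxy-2,3-dihydro-1-benzofuran-5-yl]prop-2-enoate
Conditions: LiCl, DBU, MeCN, rt
Reagents that add atoms: none
Why: Horner–Wadsworth–Emmons olefination under Masamune–Roush conditions, mild enough to leave the free primary alcohol and the dihydrobenzofuran untouched; the (E)-enoate is expected, and the alkene geometry is erased in step 9.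

Step 9
Reactants: 14 methyl (2E)-3-[(2S,3R)-2-(4-benzyloxy-3,5-dimethoxyphenyl)-3-(hydroxymethyl)-7-methoxy-2,3-dihydro-1-benzofuran-5-yl]prop-2-enoate
Product: 15 methyl 3-[(2S,3R)-2-(4-hydroxy-3,5-dimethoxyphenyl)-3-(hydroxymethyl)-7-methoxy-2,3-dihydro-1-benzofuran-5-yl]propanoate
Conditions: H2 (1 atm), 10% Pd/C, EtOAc–MeOH, rt
Reagents that add atoms: none
Why: Heterogeneous catalytic hydrogenation that saturates the conjugated alkene and hydrogenolyses the benzyl aryl ether in one operation; short exposure at atmospheric pressure in a neutral solvent is chosen so that the ring C2–O1 bond is not cleaved.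

## Compound list

1 | 5-bromovanillin (3-bromo-4-hydroxy-5-methoxybenzaldehyde) | COc1cc(C=O)cc(Br)c1O | starting material
2 | 2-bromo-4-formyl-6-methoxyphenyl trifluoromethanesulfonate | COc1cc(C=O)cc(Br)c1OS(=O)(=O)C(F)(F)F | intermediate
3 | 2-bromo-4-(dimethoxymethyl)-6-methoxyphenyl trifluoromethanesulfonate | COC(OC)c1cc(Br)c(OS(=O)(=O)C(F)(F)F)c(OC)c1 | intermediate
4 | acetosyringone (1-(4-hydroxy-3,5-dimethoxyphenyl)ethanone) | CC(=O)c1cc(OC)c(O)c(OC)c1 | starting material
5 | 1-(4-benzyloxy-3,5-dimethoxyphenyl)ethanone | CC(=O)c1cc(OC)c(OCc2ccccc2)c(OC)c1 | intermediate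
6 | dimethyl carbonate | COC(=O)OC | starting material
7 | methyl 3-(4-benzyloxy-3,5-dimethoxyphenyl)-3-oxopropanoate | COC(=O)CC(=O)c1cc(OC)c(OCc2ccccc2)c(OC)c1 | intermediate
8 | methyl (3S)-3-(4-benzyloxy-3,5-dimethoxyphenyl)-3-hydroxypropanoate | COC(=O)C[C@@H](c1cc(OC)c(OCc2ccccc2)c(OC)c1)O | intermediate
9 | methyl (3S)-3-(4-benzyloxy-3,5-dimethoxyphenyl)-2-[5-(dimethoxymethyl)-3-methoxy-2-(trifluoromethanesulfonyloxy)phenyl]-3-hydroxypropanoate (not isolated; present as its lithium alkoxide–enolate, so the chain carbon 2 has no fixed configuration) | COC(=O)C(c1cc(C(OC)OC)cc(OC)c1OS(=O)(=O)C(F)(F)F)[C@@H](c1cc(OC)c(OCc2ccccc2)c(OC)c1)O | intermediate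
10 | methyl (2S,3S)-2-(4-benzyloxy-3,5-dimethoxyphenyl)-5-(dimethoxymethyl)-7-methoxy-2,3-dihydro-1-benzofuran-3-carboxylate (2,3-trans) | COC(OC)c1cc(OC)c2c(c1)[C@H](C(=O)OC)[C@@H](c1cc(OC)c(OCc3ccccc3)c(OC)c1)O2 | intermediate
11 | [(2S,3R)-2-(4-benzyloxy-3,5-dimethoxyphenyl)-5-(dimethoxymethyl)-7-methoxy-2,3-dihydro-1-benzofuran-3-yl]methanol (not isolated) | COC(OC)c1cc(OC)c2c(c1)[C@H](CO)[C@@H](c1cc(OC)c(OCc3ccccc3)c(OC)c1)O2 | intermediate
12 | (2S,3R)-2-(4-benzyloxy-3,5-dimethoxyphenyl)-3-(hydroxymethyl)-7-methoxy-2,3-dihydro-1-benzofuran-5-carbaldehyde | O=Cc1cc(OC)c2c(c1)[C@H](CO)[C@@H](c1cc(OC)c(OCc3ccccc3)c(OC)c1)O2 | intermediate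
13 | trimethyl phosphonoacetate | COC(=O)CP(=O)(OC)OC | starting material
14 | methyl (2E)-3-[(2S,3R)-2-(4-benzyloxy-3,5-dimethoxyphenyl)-3-(hydroxymethyl)-7-methoxy-2,3-dihydro-1-benzofuran-5-yl]prop-2-enoate | COC(=O)/C=C/c1cc(OC)c2c(c1)[C@H](CO)[C@@H](c1cc(OC)c(OCc3ccccc3)c(OC)c1)O2 | intermediate
15 | methyl 3-[(2S,3R)-2-(4-hydroxy-3,5-dimethoxyphenyl)-3-(hydroxymethyl)-7-methoxy-2,3-dihydro-1-benzofuran-5-yl]propanoate | COC(=O)CCc1cc(OC)c2c(c1)[C@H](CO)[C@@H](c1cc(OC)c(O)c(OC)c1)O2 | target

## Step count and least certain steps

Total step count: 9. Longest linear sequence: 7 steps (steps 3–9, from 4); the ring A branch is steps 1–2.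

**Step 6 (key step, proposed new method).**
- What may go wrong: ring closure stalling after the C–C coupling, because oxidative addition of the P(t-Bu)3 catalyst at the hindered and by then electron-rich aryl triflate is slow. The open-chain alkoxide then has time for S–O cleavage of the triflate (triflyl transfer to the alkoxide, which would also endanger C2), for β-hydride loss from a palladium alkoxide, or for retro-aldol cleavage.
- Fallback (known chemistry, forming C2–C3 by carbenoid C–H insertion), from 1 back to 10: NaBH4 reduction of commercial 4-benzyloxy-3,5-dimethoxybenzaldehyde gives (4-benzyloxy-3,5-dimethoxyphenyl)methanol F1. Mitsunobu etherification of phenol 1 with F1 (PPh3, DIAD) gives 4-[(4-benzyloxy-3,5-dimethoxyphenyl)methoxy]-3-bromo-5-methoxybenzaldehyde F2. Acetalisation as in step 2 gives 2-[(4-benzyloxy-3,5-dimethoxyphenyl)methoxy]-1-bromo-5-(dimethoxymethyl)-3-methoxybenzene F3. Pd-catalysed coupling of the aryl bromide with the zinc enolate BrZnCH2CO2Me (Pd(dba)2, P(t-Bu)3, THF) gives methyl 2-{2-[(4-benzyloxy-3,5-dimethoxyphenyl)methoxy]-5-(dimethoxymethyl)-3-methoxyphenyl}acetate F4. Diazo transfer (4-acetamidobenzenesulfonyl azide, DBU) gives methyl 2-diazo-2-{2-[(4-benzyloxy-3,5-dimethoxyphenyl)methoxy]-5-(dimethoxymethyl)-3-methoxyphenyl}acetate F5. The chiral dirhodium carboxylate Rh2(R-PTTL)4, or its enantiomer if the sense proves opposite, should effect enantioselective carbenoid insertion into the benzylic C–H bond of the ether to give methyl (2S,3R)-2-(4-benzyloxy-3,5-dimethoxyphenyl)-5-(dimethoxymethyl)-7-methoxy-2,3-dihydro-1-benzofuran-3-carboxylate (2,3-cis) F6. NaOMe in methanol then epimerises C3 to return 10.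

**Step 5.**
- What may go wrong: erosion of enantiomeric purity, through imperfect facial selectivity with this electron-rich aryl ketone or through acid-promoted solvolysis of the benzylic alcohol in warm methanol by traces of HCl from the catalyst.
- Fallback (kinetic resolution in place of asymmetric catalysis), from 7 back to 8: NaBH4 reduction of 7 gives racemic methyl 3-(4-benzyloxy-3,5-dimethoxyphenyl)-3-hydroxypropanoate F7. Acylation with vinyl acetate catalysed by Burkholderia cepacia lipase should consume the (R)-enantiomer as methyl (3R)-3-acetoxy-3-(4-benzyloxy-3,5-dimethoxyphenyl)propanoate F8 and leave 8, which is separated by chromatography.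

**Step 7.**
- What may go wrong: ionisation of the C2–O1 bond of the electron-rich alcohol during the acidic hydrolysis, with epimerisation at C2 or ring opening.
- Fallback (acid moved to the ester stage, aldehyde regenerated by oxidation), from 10 back to 12: the acetal of 10 is hydrolysed first (dilute HCl, THF–water), where the C3 ester inductively disfavours a cation at C2, to give methyl (2S,3S)-2-(4-benzyloxy-3,5-dimethoxyphenyl)-5-formyl-7-methoxy-2,3-dihydro-1-benzofuran-3-carboxylate F9. LiAlH4 reduces ester and aldehyde together to [(2S,3R)-2-(4-benzyloxy-3,5-dimethoxyphenyl)-7-methoxy-2,3-dihydro-1-benzofuran-3,5-diyl]dimethanol F10. MnO2 in CH2Cl2 oxidises only the benzylic alcohol and returns 12.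

**Step 9.**
- What may go wrong: over-reduction by hydrogenolysis of the ring C2–O1 bond once the para-phenol of ring B is free.
- Fallback (two chemoselective operations without H2 and palladium), from 14 to 15: conjugate reduction with NaBH4 and NiCl2·6H2O in methanol gives methyl 3-[(2S,3R)-2-(4-benzyloxy-3,5-dimethoxyphenyl)-3-(hydroxymethyl)-7-methoxy-2,3-dihydro-1-benzofuran-5-yl]propanoate F11. BCl3 with pentamethylbenzene as cation scavenger in CH2Cl2 at −78 °C then removes the benzyl ether to give 15.

## Further compounds

F1 | step 6 | (4-benzyloxy-3,5-dimethoxyphenyl)methanol | OCc1cc(OC)c(OCc2ccccc2)c(OC)c1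
F2 | step 6 | 4-[(4-benzyloxy-3,5-dimethoxyphenyl)methoxy]-3-bromo-5-methoxybenzaldehyde | COc1cc(C=O)cc(Br)c1OCc1cc(OC)c(OCc2ccccc2)c(OC)c1
F3 | step 6 | 2-[(4-benzyloxy-3,5-dimethoxyphenyl)methoxy]-1-bromo-5-(dimethoxymethyl)-3-methoxybenzene | COC(OC)c1cc(Br)c(OCc2cc(OC)c(OCc3ccccc3)c(OC)c2)c(OC)c1
F4 | step 6 | methyl 2-{2-[(4-benzyloxy-3,5-dimethoxyphenyl)methoxy]-5-(dimethoxymethyl)-3-methoxyphenyl}acetate | COC(=O)Cc1cc(C(OC)OC)cc(OC)c1OCc1cc(OC)c(OCc2ccccc2)c(OC)c1
F5 | step 6 | methyl 2-diazo-2-{2-[(4-benzyloxy-3,5-dimethoxyphenyl)methoxy]-5-(dimethoxymethyl)-3-methoxyphenyl}acetate | COC(=O)C(=[N+]=[N-])c1cc(C(OC)OC)cc(OC)c1OCc1cc(OC)c(OCc2ccccc2)c(OC)c1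
F6 | step 6 | methyl (2S,3R)-2-(4-benzyloxy-3,5-dimethoxyphenyl)-5-(dimethoxymethyl)-7-methoxy-2,3-dihydro-1-benzofuran-3-carboxylate (2,3-cis) | COC(OC)c1cc(OC)c2c(c1)[C@@H](C(=O)OC)[C@@H](c1cc(OC)c(OCc3ccccc3)c(OC)c1)O2
F7 | step 5 | methyl 3-(4-benzyloxy-3,5-dimethoxyphenyl)-3-hydroxypropanoate (racemic) | COC(=O)CC(O)c1cc(OC)c(OCc2ccccc2)c(OC)c1
F8 | step 5 | methyl (3R)-3-acetoxy-3-(4-benzyloxy-3,5-dimethoxyphenyl)propanoate | COC(=O)C[C@H](c1cc(OC)c(OCc2ccccc2)c(OC)c1)OC(C)=O
F9 | step 7 | methyl (2S,3S)-2-(4-benzyloxy-3,5-dimethoxyphenyl)-5-formyl-7-methoxy-2,3-dihydro-1-benzofuran-3-carboxylate | O=Cc1cc(OC)c2c(c1)[C@H](C(=O)OC)[C@@H](c1cc(OC)c(OCc3ccccc3)c(OC)c1)O2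
F10 | step 7 | [(2S,3R)-2-(4-benzyloxy-3,5-dimethoxyphenyl)-7-methoxy-2,3-dihydro-1-benzofuran-3,5-diyl]dimethanol | OCc1cc(OC)c2c(c1)[C@H](CO)[C@@H](c1cc(OC)c(OCc3ccccc3)c(OC)c1)O2
F11 | step 9 | methyl 3-[(2S,3R)-2-(4-benzyloxy-3,5-dimethoxyphenyl)-3-(hydroxymethyl)-7-methoxy-2,3-dihydro-1-benzofuran-5-yl]propanoate | COC(=O)CCc1cc(OC)c2c(c1)[C@H](CO)[C@@H](c1cc(OC)c(OCc3ccccc3)c(OC)c1)O2
A1 | alternative 1 | 2-[(2S,3S)-3-allyl-2-(4-benzyloxy-3,5-dimethoxyphenyl)-5-(dimethoxymethyl)-7-methoxy-2,3-dihydro-1-benzofuran-2-yl]-4,4,5,5-tetramethyl-1,3,2-dioxaborolane (aryl and allyl trans) | COC(OC)c1cc(OC)c2c(c1)[C@H](CC=C)[C@@](B3OC(C)(C)C(C)(C)O3)(c1cc(OC)c(OCc3ccccc3)c(OC)c1)O2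
A2 | alternative 1 | 2-[5-(dimethoxymethyl)-7-methoxy-1-benzofuran-2-yl]-4,4,5,5-tetramethyl-1,3,2-dioxaborolane | COC(OC)c1cc(OC)c2oc(B3OC(C)(C)C(C)(C)O3)cc2c1
A3 | alternative 1 | (4-benzyloxy-3,5-dimethoxyphenyl)lithium | [Li]c1cc(OC)c(OCc2ccccc2)c(OC)c1
A4 | alternative 2 | methyl 3-[(2S,3R)-3-(tert-butyldimethylsilyloxymethyl)-2-(4-hydroxy-3,5-dimethoxyphenyl)-7-methoxy-2,3-dihydro-1-benzofuran-5-yl]propanoate | COC(=O)CCc1cc(OC)c2c(c1)[C@H](CO[Si](C)(C)C(C)(C)C)[C@@H](c1cc(OC)c(O)c(OC)c1)O2
A5 | alternative 2 | methyl 3-{4-(tert-butyldimethylsilyloxy)-3-[(2R)-1-(tert-butyldimethylsilyloxy)-3-(4-hydroxy-3,5-dimethoxyphenyl)propan-2-yl]-5-methoxyphenyl}propanoate | COC(=O)CCc1cc(OC)c(O[Si](C)(C)C(C)(C)C)c(c1)[C@H](CO[Si](C)(C)C(C)(C)C)Cc1cc(OC)c(O)c(OC)c1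
A6 | alternative 3 | methyl (2S,3S)-5-bromo-7-methoxy-2-(3,5-dimethoxy-4-pivaloyloxyphenyl)-2,3-dihydro-1-benzofuran-3-carboxylate (2,3-trans) | Brc1cc(OC)c2c(c1)[C@H](C(=O)OC)[C@@H](c1cc(OC)c(OC(=O)C(C)(C)C)c(OC)c1)O2
A7 | alternative 3 | (2S)-6-bromo-8-methoxy-2-(3,5-dimethoxy-4-pivaloyloxyphenyl)chroman-4-one | O=C1C[C@@H](c2cc(OC)c(OC(=O)C(C)(C)C)c(OC)c2)Oc2c(OC)cc(Br)cc12
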